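(Readings and results were generated by integration on assumed constants, and the scatter is random.)

| setting | theta | dusk | winter | dawn |
|---|---|---|---|---|
| E | 0.17 M | 0.11 M | 0.11 M | 0.11 M |
| temperature | 20 °C | 20 °C | 5 °C |  |
| remark | run made earlier |  |  | at 5 °C until 8.0 min, from then on at 20 °C |
| time |  | 15 min | 15 min | 15 min |

theta run (percent of the E charged): time / min: X / % = 0.333: 20.1; 0.500: 25.4; 0.833: 32.6; 1.33: 35.0; 2.00: 33.3; 3.00: 28.3; 5.00: 19.3

(readings scatter by 0.3 percentage points)

- the earlier runs were read with a standard deviation of 0.3 percentage points
- in a conversion D counts as not yet reacted; Z counts as reacted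
- the earlier runs do not show what temperature does; that part of a forecast is a guess

1. the flask that comes out highest in amount of X, in percent of the E charged, or "all alike" when all lie within 1.5 percentage points (dusk / winter / dawn / all alike)
2. X at the end, in percent of the E charged, dusk
3. X at the end, in percent of the E charged, winter
4. X at the end, in percent of the E charged, dawn

In the theta run [X] is a leftover from 1.33 min on: it reads 35.0 % there, above its neighbours, then sinks to 19.3 % by 5.00 min. X behaves as the intermediate of consecutive reactions, so at that peak control passes from its making to its loss. The last readings give a tail rate of 0.182 /min. If percentages carry over between charges, dusk, at the same temperature, should hold 3.13 % at 15 min.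

The readings do not show temperature, so we assume that cold slows every step by one factor s, which puts a cold flask read at time t at t/s on the theta curve. The crossing factor, reading time over the time of the highest theta reading, is the slowing that puts a flask on that highest reading: 11.3 at 15 min. A smaller s puts it on the falling side.

Now turn the question round. For any s above one, dawn stands later on the curve than winter, beyond the last reading. On that assumption and the extended tail, to pass winter, dawn or dusk needs winter on the rising side, earlier than the first reading, and by this reckoning that takes s above 45.0. We guess s = 4, which is below the crossing factor. Our reckoning then gives winter 24.2 % and dawn 9.33 %, so we commit to winter.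

The forecast gives winter, with dusk 3 % (2.2 % to 5.5 %), winter 23.5 % (13 % to 33 %) and dawn 9 % (6 % to 14 %): “Winter comes out highest.”

The flasks give dusk 3.66 %, winter 27.8 % and dawn 11.1 %, so winter leads.

    E → X (k = 0.00207 /s, Ea = 86.0 kJ/mol)
    Z → L (k = 7.25 × 10⁻⁴ /s, Ea = 91.0 kJ/mol)
    X → G (k = 9.98 × 10⁻⁴ /s, Ea = 83.0 kJ/mol)
    D → Q (k = 0.00310 /s, Ea = 88.0 kJ/mol)
    D ⇌ Z (K = 1.53, k = 0.0283 /s, Ea = 65.0 kJ/mol, ΔH = −44.0 kJ/mol)
    E ⇌ D (K = 0.0894, k = 7.36 × 10⁻⁴ /s, Ea = 92.0 kJ/mol, ΔH = −35.0 kJ/mol)
    X ⇌ J (K = 1.10, k = 0.00192 /s, Ea = 78.0 kJ/mol, ΔH = −6.00 kJ/mol)
    (constants at 5 °C)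

Winter's [X] falls from 31.0 % at 7.50 min to 27.8 % at 15.0 min, so at the end that flask stands past its peak, the side on which a slowing below 11.3 puts it. The largest single effect on the gap between dusk and winter is what temperature does to the passing of X into G: dusk minus winter is −24 percentage points, and 2.5 points with that effect taken away.

Winter read at 4.0 min has a crossing factor of 3.01, below our 4, so it should stand before its peak. It holds 26.5 %, on the way up to 31.0 % at 7.50 min, with 54.3 % of E left.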